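**Plan**
- **Cuts:** (i) C12–C13 of the side chain, after C13 is taken back to a ketone, which gives a 2-furoyl chloride and a C12 alkylzinc ester. (ii) O1–C2 of the furan, which unfolds the furoic acid into a 3-bromo-2-pyrone. (iii) The pyrone at O1–C2 and C5–C6, which gives methyl 3-methylbut-2-enoate and hexanoyl chloride.
- **Enabling feature:** furan O1, C2 (chain), C3 (CH3), C4 (H) and C5 (pentyl) are pyrone O1, C3, C4, C5 and C6 in unchanged order. The pyrone carbonyl carbon C2 is pushed out of the ring and becomes C13 of the tridecanoic acid.
- **Forward order:** pyrone ring (steps 1–2), Br at C3 (step 3), contraction to the furan, the only ring of the target (step 4), chain joined at the carboxyl carbon (steps 5–7), deoxygenation and ester cleavage in one pot (step 8).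
- **Stereochemistry:** the target has no stereocentre and no stereogenic alkene. The one geometric need, a cis C=C between the enolate oxygen and the C–Br carbon after ring opening, is inherited from the six-membered ring.

Key step: step 4

Remark: keto ester 3 is expected as a mixture of alkene isomers, so its SMILES carries no geometry. All isomers converge on 4 in step 2.

Step 1
Reactants: 1 hexanoyl chloride; 2 methyl 3-methylbut-2-enoate
Product: 3 methyl 3-methyl-5-oxodec-2-enoate (alkene isomer mixture)
Conditions: AlCl3 (2.2 equiv), CH2Cl2, 0 °C to reflux; ice/aq HCl
Reagents that add atoms: none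
Why: Aliphatic Friedel–Crafts (Kondakov-type) acylation in its vinylogous form: the AlCl3-bound ester reacts through its γ-carbon with the hexanoyl cation and loses a proton, a reaction type run routinely to reach 6-alkyl-4-methyl-2-pyrones, and since both γ-methyl groups give the same constitution only alkene isomers can arise.

Step 2
Reactants: 3 methyl 3-methyl-5-oxodec-2-enoate
Product: 4 4-methyl-6-pentyl-2H-pyran-2-one
Conditions: AcOH, conc. H2SO4 (10% v/v), reflux
Reagents that add atoms: none
Why: Acid-catalysed enol lactonisation (6-exo-trig attack of the C5 enol oxygen on the ester carbonyl, loss of methanol); the acid interconverts the alkene isomers through the deconjugated form so that all material drains through the Z isomer into the conjugated 2-pyrone.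

Step 3
Reactants: 4 4-methyl-6-pentyl-2H-pyran-2-one
Product: 5 3-bromo-4-methyl-6-pentyl-2H-pyran-2-one
Conditions: Br2 (1.0 equiv), CH2Cl2, 0 °C to rt, dark
Reagents that add atoms: bromine, BrBr
Why: Electrophilic halogenation of a 2-pyrone by addition–elimination: C3 is the far end of the O1–C6=C5–C4=C3 dienol ether and has only the flat carbonyl as second neighbour, whereas C5 is wedged between methyl and pentyl, so 4,6-disubstituted 2-pyrones are known to take the first bromine at C3, and darkness with one equivalent of Br2 should hold back side-chain and double bromination.

Step 4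
Reactants: 5 3-bromo-4-methyl-6-pentyl-2H-pyran-2-one
Product: 7 3-methyl-5-pentylfuran-2-carboxylic acid, via ring-opened bromo keto carboxylate 6 (not isolated)
Conditions: aq KOH (4 M, 5 equiv), a little EtOH, reflux; then cold aq HCl to pH 2
Reagents that add atoms: potassium hydroxide, [K+].[OH-] (its oxygen becomes one carboxyl oxygen)
Why: Hydroxide adds to the lactone carbonyl C2 and breaks the C2–O1 bond, which gives carboxylate 6, where the former O1 is the enolate oxygen of the pentyl ketone and lies on the same side of the former C5=C6 double bond as the bromine-bearing carbon. This oxygen then makes the O1–C2 bond of the furan and expels bromide, either after a proton shift to the α-bromo-β,γ-unsaturated carboxylate (sp3 C–Br, 5-exo-tet O-alkylation, then an aromatising proton shift) or directly by addition–elimination at the vinylic carbon (formally 5-endo-trig, the path accepted for 3-halocoumarins). The closest known reaction type is the alkaline contraction of 3-halo-2-pyrones to 2-furoic acids, the monocyclic form of the Perkin coumarin-to-benzofuran rearrangement, which is established for 4,6-disubstituted 3-bromo-2-pyrones. No stereocentre is formed. The step needs O-alkylation rather than C-alkylation of the enolate (3-exo closure to a methylenecyclopropane) and ring closure faster than attack of external hydroxide on the C–Br carbon; the cis geometry inherited from the six-membered ring, the absence of a second acceptor group at the former C5 and the gain of furan aromaticity secure this, and moderately concentrated rather than fused alkali is chosen for the same reason. The product stays as its carboxylate until cold acidification, which guards the electron-rich furoic acid against decarboxylation.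

Step 5
Reactants: 7 3-methyl-5-pentylfuran-2-carboxylic acid
Product: 8 3-methyl-5-pentylfuran-2-carbonyl chloride (used crude after evaporation)
Conditions: (COCl)2 (1.3 equiv), DMF (cat.), CH2Cl2, 0 °C to rt
Reagents that add atoms: oxalyl chloride, O=C(Cl)C(=O)Cl
Why: Acid chloride formation through the chloroiminium (Vilsmeier-type) species from DMF and oxalyl chloride; the acyl group deactivates the furan enough to tolerate the HCl formed, and everything else leaves as gas.

Step 6
Reactants: 9 methyl 12-bromododecanoate
Product: 10 (12-methoxy-12-oxododecyl)zinc bromide (titrated THF solution, used as such)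
Conditions: Zn dust (1.5 equiv; activated with BrCH2CH2Br and Me3SiCl, a few mol % each), LiCl (1.5 equiv), THF, 50 °C
Reagents that add atoms: zinc, [Zn]
Why: LiCl-promoted direct insertion of zinc into a primary C–Br bond, a standard route to ester-bearing alkylzinc halides because the C–Zn bond does not attack the methyl ester.

Step 7
Reactants: 8 3-methyl-5-pentylfuran-2-carbonyl chloride; 10 (12-methoxy-12-oxododecyl)zinc bromide (1.2 equiv)
Product: 11 methyl 13-(3-methyl-5-pentylfuran-2-yl)-13-oxotridecanoate
Conditions: Pd(PPh3)4 (3 mol %), THF, 0 °C to rt
Reagents that add atoms: none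
Why: Negishi acylation: zerovalent palladium inserts into the C–Cl bond of 8, transmetalation from 10 and fast reductive elimination from the acyl(alkyl)palladium species give the ketone without β-hydride loss, second addition or attack on the ester.

Step 8
Reactants: 11 methyl 13-(3-methyl-5-pentylfuran-2-yl)-13-oxotridecanoate
Product: 14 13-(3-methyl-5-pentylfuran-2-yl)tridecanoic acid, via keto carboxylate 12 (not isolated), via hydrazone 13 (not isolated)
Conditions: KOH (6 equiv), diethylene glycol, 100 °C; N2H4·H2O (5 equiv), 130 °C; water distilled off to 195–200 °C, argon; cold aq HCl to pH 3–4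
Reagents that add atoms: potassium hydroxide, [K+].[OH-] (one carboxyl oxygen); hydrazine hydrate, NN.O (nitrogen only in 13, lost as N2)
Why: Wolff–Kishner reduction in the Huang-Minlon form, well established for 2-acylfurans because the furan tolerates hot base but not Clemmensen acid; saponifying first keeps hydrazine from being tied up as an acyl hydrazide, and hydrazone 13 then loses N2 to leave the C13 methylene.

**Compound list**
1 | hexanoyl chloride | CCCCCC(=O)Cl | starting material
2 | methyl 3-methylbut-2-enoate | CC(C)=CC(=O)OC | starting material
3 | methyl 3-methyl-5-oxodec-2-enoate (alkene isomer mixture) | CCCCCC(=O)CC(C)=CC(=O)OC | intermediate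
4 | 4-methyl-6-pentyl-2H-pyran-2-one | CCCCCc1cc(C)cc(=O)o1 | intermediate
5 | 3-bromo-4-methyl-6-pentyl-2H-pyran-2-one | CCCCCc1cc(C)c(Br)c(=O)o1 | intermediate
6 | potassium (2E)-2-bromo-3-methyl-5-oxodec-2-enoate (reacts through its enolate) | CCCCCC(=O)C/C(C)=C(/Br)C(=O)[O-].[K+] | intermediate
7 | 3-methyl-5-pentylfuran-2-carboxylic acid | CCCCCc1cc(C)c(C(=O)O)o1 | intermediate
8 | 3-methyl-5-pentylfuran-2-carbonyl chloride | CCCCCc1cc(C)c(C(=O)Cl)o1 | intermediate
9 | methyl 12-bromododecanoate | COC(=O)CCCCCCCCCCCBr | starting material
10 | (12-methoxy-12-oxododecyl)zinc bromide | COC(=O)CCCCCCCCCCC[Zn]Br | intermediate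
11 | methyl 13-(3-methyl-5-pentylfuran-2-yl)-13-oxotridecanoate | CCCCCc1cc(C)c(C(=O)CCCCCCCCCCCC(=O)OC)o1 | intermediate
12 | potassium 13-(3-methyl-5-pentylfuran-2-yl)-13-oxotridecanoate | CCCCCc1cc(C)c(C(=O)CCCCCCCCCCCC(=O)[O-])o1.[K+] | intermediate
13 | potassium 13-hydrazinylidene-13-(3-methyl-5-pentylfuran-2-yl)tridecanoate | CCCCCc1cc(C)c(C(=NN)CCCCCCCCCCCC(=O)[O-])o1.[K+] | intermediate
14 | 13-(3-methyl-5-pentylfuran-2-yl)tridecanoic acid | CCCCCc1cc(C)c(CCCCCCCCCCCCC(=O)O)o1 | target

**Step count**
Total steps: 8. The longest linear sequence is 7 (steps 1, 2, 3, 4, 5, 7, 8). Step 6 is a one-step side branch.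

**Steps most likely to fail**

1. **Step 4.**
   - What may go wrong: after the lactone opens, the enolate may alkylate through carbon (three-membered ring closure). External hydroxide may displace bromide, or the vinylogous β-keto acid may fragment before the C–O bond forms.
   - Fallback: opening and closure are separated, and the C–O bond is made by metal catalysis. The fallback sets out from 5.
   - NaOMe in MeOH at 0 °C to rt should open the lactone to methyl (2E)-2-bromo-3-methyl-5-oxodec-2-enoate F1.
   - The C4 methylene of F1 is a vinylogous β-keto ester position. Copper-catalysed intramolecular O-vinylation of its enolate (CuI, 1,10-phenanthroline, Cs2CO3, dioxane, 80 °C) should give methyl 3-methyl-5-pentylfuran-2-carboxylate F2.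
   - LiOH in THF/H2O then returns to the route at 7.

2. **Step 3.**
   - What may go wrong: bromination may spread over C3 and C5 or stray into the allylic and side-chain positions, and the monobromo isomers may be hard to separate.
   - Fallback: the need for selectivity is removed. The fallback sets out from 4.
   - Excess Br2 in warm AcOH should brominate both ring positions to 3,5-dibromo-4-methyl-6-pentyl-2H-pyran-2-one F3.
   - The same aqueous KOH contraction, which can only use the C3 bromide, should give 4-bromo-3-methyl-5-pentylfuran-2-carboxylic acid F4.
   - Hydrogenolysis of the remaining C–Br bond (H2 at 1 atm, Pd/C, NaOAc, MeOH) returns to the route at 7.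

3. **Step 8.**
   - What may go wrong: hydrazone formation may be slow at the ketone flanked by the 3-methyl group, azine formation may compete, or the electron-rich trialkylfuran may degrade thermally or oxidatively near 200 °C.
   - Fallback: a hydride-based deoxygenation near room temperature. The fallback sets out from 11.
   - TsNHNH2 in EtOH should give the tosylhydrazone F5.
   - Catecholborane in CHCl3 at 0 °C, followed by NaOAc·3H2O at reflux (tosylhydrazone reduction of the Caglioti type), should give methyl 13-(3-methyl-5-pentylfuran-2-yl)tridecanoate F6.
   - LiOH in THF/H2O with mild acidification returns to the route at 14.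

**Further compounds**
F1 | step 4 | methyl (2E)-2-bromo-3-methyl-5-oxodec-2-enoate | CCCCCC(=O)C/C(C)=C(/Br)C(=O)OC
F2 | step 4 | methyl 3-methyl-5-pentylfuran-2-carboxylate | CCCCCc1cc(C)c(C(=O)OC)o1
F3 | step 3 | 3,5-dibromo-4-methyl-6-pentyl-2H-pyran-2-one | CCCCCc1oc(=O)c(Br)c(C)c1Br
F4 | step 3 | 4-bromo-3-methyl-5-pentylfuran-2-carboxylic acid | CCCCCc1oc(C(=O)O)c(C)c1Br
F5 | step 8 | methyl 13-(3-methyl-5-pentylfuran-2-yl)-13-[2-(4-methylbenzenesulfonyl)hydrazinylidene]tridecanoate | CCCCCc1cc(C)c(C(=NNS(=O)(=O)c2ccc(C)cc2)CCCCCCCCCCCC(=O)OC)o1
F6 | step 8 | methyl 13-(3-methyl-5-pentylfuran-2-yl)tridecanoate | CCCCCc1cc(C)c(CCCCCCCCCCCCC(=O)OC)o1
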